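Of the amount of starting material charged, the grey run keeps 60.4% after 2.50 d, while the amber run, with the charge and the catalyst both doubled, keeps 40.9%. At that time the target reads 3.9% in grey and 2.1% in amber.

| flask | starting material | catalyst | temperature | remark | time |
|---|---|---|---|---|---|
| grey | 0.091 M | 2.1 mM | 45 °C | run made earlier |  |
| green | 0.091 M | 8.6 mM | 95 °C | run made earlier |  |
| amber | 0.18 M | 4.3 mM | 45 °C | run made earlier |  |
| west | 0.091 M | 4.3 mM | 80 °C |  | 4.0 d |
| south-east | 0.091 M | 4.3 mM | 140 °C |  | 4.0 d |
| north-west | 0.091 M | 4.3 mM | 110 °C |  | 4.0 d |
| north | 0.091 M | 4.3 mM | 50 °C |  | 4.0 d |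

- grey (time / d: target / %, starting material / %): 2.50: 3.9, 60.4; 5.00: 3.0, 39.6; 12.0: 6.1, 16.1; 30.0: 8.8, 4.5
- green (time / d: target / %, starting material / %): 0.625: 12.0, 2.2; 1.25: 9.1, 3.2; 2.08: 7.5, 1.5; 2.50: 6.6, 2.4
- amber (time / d: target / %, starting material / %): 2.50: 2.1, 40.9; 5.00: 2.3, 22.4; 12.0: 3.4, 6.6; 30.0: 5.7, 2.5

(readings scatter by 0.5 percentage points)

- a reading or a percentage of target counts all its forms, free or not

* the flask that comes out highest in amount of target, in percent of the starting material charged, or "all alike" when all lie within 1.5 percentage points (west / south-east / north-west / north / all alike)
* target at the end, in percent of the starting material charged, west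
* target at the end, in percent of the starting material charged, south-east
* target at the end, in percent of the starting material charged, north-west
* target at the end, in percent of the starting material charged, north

I picture two extreme flasks. In the first, starting material is lost through the catalyst, a pseudo-first-order loss whose percent curve ignores the charge. In the second, two molecules of starting material meet, and the constant grows with c(starting material).

Between them stands one concentration, the crossing concentration c×, at which both losses are equal. In grey, the apparent constant is 0.202 /d early and 0.0708 /d late, while the mean concentration falls from 0.0730 M to 0.00937 M. The slope therefore reads 2.06 /M/d, and scaled to 4.3 mM of catalyst at 45 °C, c× reads about 0.0513 M, a reading that carries the scatter of these percentages.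

As a check from a different run, these numbers reckon 0.366 /d for early amber, and amber reads 0.358 /d.

A flask with both losses lies between the extremes. With x the charge over c×, the second-order share of what is spent to the end is 1 − ln(1 + x)/x. The charge of 0.091 M lies above this reading of c×, so x is 1.77 and my estimate of the share at 45 °C with 4.3 mM of catalyst is 42.4%. This says how the starting material goes, not how much target stands.

The forecast gives 9% for west, 2% for south-east, 4.5% for north-west and 4% for north, and names west as highest: “80 °C sits near the maximum”.

The flasks give 13.6% in west, 3.22% in south-east, 5.36% in north-west and 5.12% in north, so west is highest.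

    starting material ⇌ target (K = 3.60, k = 0.0633 /h, Ea = 128 kJ/mol, ΔH = −10.0 kJ/mol)
    starting material + catalyst ⇌ isomer of the product + catalyst, rate k2*[starting material]*[catalyst] forward; the back reaction follows from the equilibrium constant (K = 28.0, k = 30.7 /M/h, Ea = 83.0 kJ/mol, ΔH = 14.0 kJ/mol)
    crystals ⇌ target, rate k3*(cs3 - [target]) while solid is left; crystals form when [target] > cs3 (solubility = 48.0 mM, k = 4.17 /h)
    2 starting material → homo dimer (k = 0.511 /M/h, Ea = 69.0 kJ/mol)
    (constants at 80 °C)

West holds 64.1% isomer of the product and 19.5% homo dimer beside its target, yet it still leads the other flasks by 8.2 percentage points. South-east holds 13.0% homo dimer. Taking that as the share in south-east, and with small x the share near half of x, I get an apparent c× of about 0.351 M there, above the 0.0513 M read at 45 °C. Its neighbour, charged with 0.36 M and all else held, gets x = 1.03, and I reckon a share of 31.3%. That neighbour holds 2.39% target, 61.7% isomer of the product and 34.8% homo dimer.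

The readings are calculated for substances that don't exist; scatter was added.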